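## Structural features

The target joins two 5,7-dimethoxycoumarin units through their C8 carbons to a 1,4-dimethylcyclohex-3-ene. The ring is numbered C1 (quaternary: methyl and the ethenyl carbon Ca), C2 and C3 (methylenes), C4 (methyl-bearing alkene carbon), C5 (alkene CH) and C6 (CH carrying coumarin B); coumarin A sits on Cb of the E-configured Ca=Cb link. C1 and C6 are the only stereocentres, they are adjacent, and coumarin B is cis to Ca; C1 is an all-carbon quaternary centre (R) and C6 is allylic and benzylic at once (R). Fragile points are the two coumarin lactones (opened by hydroxide or alkoxide, prone to conjugate addition and photodimerisation), the electron-rich dimethoxyarenes, the acid-sensitive C4=C5 alkene and the doubly activated C6–H. In addition, Cb=Ca–C1–C6–C5=C4 is a 1,5-diene across a weak C1–C6 bond, so strong prolonged heating invites Cope-type or cycloreversion processes. The real difficulty is the vicinal quaternary/tertiary pair in relative and absolute sense, flanked by two bulky, constitutionally identical aryl groups. The key step exploits that O1 of coumarin B is ortho to the C8–C6 bond and that Ca is cis to ring B. An acyl tether C1–C(=O)–O–aryl, with Ca as the carbonyl carbon, therefore closes a six-membered lactone, and an extra C2=C3 alkene makes C1 the prochiral centre of a symmetrical 1,4-dimethylcyclohexa-2,5-diene.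

## Logic of the disconnections

19 is cut at the Cb–C8 bond of ring A into 16 and 18. The cut is convergent, both halves carry a finished coumarin, and the E geometry is free of charge because C1 has no hydrogen, so palladium on Ca can only eliminate toward Cb. The forward step must couple a terminal alkene on a quaternary carbon with a di-ortho-substituted aryl iodide under a base that leaves both lactones closed.

18 is cut at the C8–I bond to 17. The gain is a one-step entry from a commercial coumarin; the demand is attack at C8 and not at C6 or C3.

16 is cut through the pyranone of ring B (O1–C2 and C3=C4) to 14, by way of 15. This reduces coumarin B to a salicylaldehyde and lets its ring oxygen be the phenol oxygen that served earlier as tether atom. The forward annulation must run well below the temperatures that threaten the 1,5-diene, which an intramolecular Wittig closure does.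

14 is cut at the formyl–aryl bond to 13. The demand is formylation at the single free carbon ortho to the hydroxyl group and not at the more exposed carbon between the two methoxy groups, which calls for a phenoxide-templated method.

13 is cut at Ca=CH2 to 11, by way of 12. The alkene carbon Ca is recognised as the lactol carbon and the phenol as the lactol oxygen, so the tether is dismantled and the styryl handle created in one operation. The forward olefination meets a neopentyl aldehyde that cannot enolise, so no stereocentre is at risk.

11 is cut at the C–H bond of the lactol carbon to 10; the demand is a partial reduction of an aryl lactone that stops at the hemiacetal.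

10 is cut at the two C–H bonds on C2 and C3 to 9. This restores the second ring alkene, which is the price of a symmetrical precursor. The forward step must saturate a cis-disubstituted alkene of a conjugated diene and leave the trisubstituted C4=C5 alkene and the C6 stereocentre alone.

9 is cut at the C6–aryl bond, opening the lactone ring, to 8. Both stereocentres disappear and an achiral ester remains. The forward step must choose one of two enantiotopic alkenes, must reach the ester rotamer that allows ring closure, and needs the C4 hydrogen on the tether face for β-hydride elimination; hence only the cis isomer of 8 is admissible. Iodide is kept as the leaving group so that halide abstraction by silver opens the cationic pathway.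

8 is cut at the ester C–O bond to 4 and 6, by way of 7. Iodine is placed on the phenol before acylation because an iodonium source would attack the diene of 8. The demands are a mild acylation of a hindered phenol and isomerically pure 4.

6 is cut at the C–I bond to 5; the demand is substitution ortho to the hydroxyl group.

4 is cut at the C1–CH3 bond and at the ring C–H bond formed on reduction to 1 and 2, by way of 3. The gain is a one-flask entry from a commodity acid; the cost is that the C1/C4 relationship is not controlled and the cis isomer must be isolated.

## Other disconnections considered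

Alternative 1: The cut removes the ring bond C5–C6 and the C6–aryl bond together, so that C6 becomes a carbene carbon. In the forward sense zerovalent palladium inserts into the C–I bond of the Z-alkenyl iodide A2, an acyclic N-tosylhydrazone that already holds the C1 stereocentre and a silyl alkyne as the future styryl arm. Base converts the hydrazone into a diazo group, the palladium carbene at C6 takes up the alkenyl group (C5–C6 bond, ring closure), and the η3-allylpalladium over C6–C5–C4 is intercepted at C6 by the boronic acid A3 to give A1.
- In its favour: coumarin B arrives intact, so the formylation and annulation of the chosen plan fall away (better). No ester rotamer has to be overcome and no surplus alkene has to be hydrogenated (better). The hydrazone carbon has no α-hydrogen, so the usual competing alkene formation is excluded.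
- Against it: C1 must be made beforehand as a non-racemic acyclic quaternary centre bearing methyl, alkynyl, formyl and a homoallyl chain, which needs its own asymmetric step and a long precursor synthesis. The configuration at C6 would rest on 1,2-induction between a methyl and a slender alkynyl group when the aryl is delivered from palladium, a weak handle. A3 is a di-ortho-substituted, electron-rich boronic acid, slow to transmetalate and prone to protodeboronation. After A1 the alkyne must still be unmasked and turned into the E-styryl arm.
- Comparison: equal or better in convergence and in economy at ring B. It is weaker in stereocontrol, because two separate events, one only substrate-biased, replace a single catalyst-controlled desymmetrisation in which the tether leaves no choice but cis. The step count would be expected to be higher because of A2.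

Alternative 2: The cut is the C4=C5 alkene, traced back to the cyclobutene A5, in which Ca and C5 are the alkene carbons of the four-membered ring, C1 and C6 its sp3 carbons, and C1 carries a 3-methylbut-3-enyl chain. In the forward sense a ruthenium alkylidene (second-generation Grubbs catalyst) opens the strained ring and the alkylidene on C5 closes onto the isopropenyl group to give A4, which is identical with compound 16 of the chosen plan.
- In its favour: the key step touches neither stereocentre, so it cannot fail on configuration (equal or better). Ruthenium carbenes tolerate coumarins, and strain release drives the opening. Because A4 equals 16, only the final Heck coupling remains, so the sequence after the key step is shorter (better).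
- Against it: the whole stereochemical problem moves into A5, a cyclobutene with adjacent quaternary and aryl-bearing stereocentres (aryl cis to methyl) needed as one enantiomer, for which no general enantioselective [2+2] entry with such a hindered aryl group is at hand. Ring opening can also place ruthenium on Ca; that alkylidene would close to a cyclopentene, a regiochemical branch absent from the chosen plan. Closing a trisubstituted alkene onto a 1,1-disubstituted partner is the slow direction of ring-closing metathesis.
- Comparison: cleaner once the precursor exists and equal in the last coupling, but it gives no answer of its own to how C1 and C6 are created. The chosen plan creates both from an achiral ester three steps from commodity chemicals.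

Alternative 3: The cut takes out C1–C2 and C5–C6, a retro-[4+2] in which C1 and C6 are C3 and C4 of a coumarin. In the forward sense the 3,4-alkene of A7, activated by chelation of its two carbonyl groups to Cu(OTf)2 bearing a chiral bis(oxazoline), adds the silyl diene A8 to give A6. A6 is cis-fused and carries an allylsilane at C5, whose protodesilylation would move the alkene into the C4=C5 position.
- In its favour: two ring bonds and both permanent stereocentres form at once. Cis fusion follows from the dienophile geometry with the same certainty as from the tether (equal). No diastereomer separation and no selective hydrogenation are needed (better). A7 and A8 are each one or two steps from commercial materials (better than the route to 8). A6 is the same kind of tricyclic aryl lactone as 10, so the later conversion of the lactone carbonyl into Ca and of the phenol oxygen into ring B could be taken over unchanged.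
- Against it: the 5- and 7-methoxy groups feed electron density into C4 of A7 and make it a reluctant dienophile, and the terminal silyl group slows the diene, so forcing conditions would be needed exactly where the catalyst must control the face. Regiochemistry rests on the methyl group alone. The quaternary substituent arrives as CO2Me and not as CH3, so it must be differentiated from the lactone, reduced to a neopentyl alcohol and deoxygenated next to a vinyl group, at least three further steps of doubtful reliability.
- Comparison: shorter and safer before the key step, longer and less safe after it. The chosen plan brings the C1 methyl group at the right oxidation level from the start.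

Key step: step 4

Remark: the antipode of BINAP that leads into the (6aS,10aS) series cannot be fixed on paper; BINAP stands for whichever antipode gives compound 9.

## Steps

Step 1
Reactants: 1 4-methylbenzoic acid (p-toluic acid); 2 iodomethane
Product: 4 cis-1,4-dimethylcyclohexa-2,5-diene-1-carboxylic acid, via dilithium enediolate 3 (not isolated)
Conditions: Li, NH3(l), THF, −78 °C; then 2, −78 °C to rt; aq. NH4Cl, then HCl to pH 2; cis isomer isolated by fractional crystallisation
Reagents that add atoms: none
Why: Birch reduction of the carboxylate stops at the 1,4-dihydro enediolate 3 (protonation para to the carboxylate by ammonia), which is methylated at the ipso carbon by 2 (Birch reductive alkylation); the remote C4 methyl gives no useful facial bias, so both diastereomers are expected and only the cis acid, in which CO2H and H-4 share one face, is taken on.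

Step 2
Reactants: 5 3,5-dimethoxyphenol
Product: 6 2-iodo-3,5-dimethoxyphenol
Conditions: NIS (1.0 equiv), CH2Cl2, −40 to 0 °C
Reagents that add atoms: N-iodosuccinimide, O=C1CCC(=O)N1I
Why: Electrophilic aromatic iodination; C2 is ortho to the hydroxyl group, which also hydrogen-bonds the reagent, and para to a methoxy group, whereas the competing C4 lies between two methoxy groups and is more shielded toward the large iodine electrophile; one equivalent at low temperature limits di-iodination, and any 4-iodo isomer is removed by chromatography.

Step 3
Reactants: 4 cis-1,4-dimethylcyclohexa-2,5-diene-1-carboxylic acid; 6 2-iodo-3,5-dimethoxyphenol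
Product: 8 2-iodo-3,5-dimethoxyphenyl cis-1,4-dimethylcyclohexa-2,5-diene-1-carboxylate, via acid chloride 7 (not isolated)
Conditions: (COCl)2, cat. DMF, CH2Cl2, 0 °C; then 6, Et3N, cat. DMAP, CH2Cl2, 0 °C to rt
Reagents that add atoms: none
Why: Acyl chloride formation under catalytic-DMF conditions at 0 °C avoids the acid- and heat-promoted decarbonylative aromatisation open to dienyl acids, and DMAP-catalysed acylation of the hindered phenol then gives the aryl ester (nucleophilic acyl substitution); no stereocentre is touched.

Step 4
Reactants: 8 2-iodo-3,5-dimethoxyphenyl cis-1,4-dimethylcyclohexa-2,5-diene-1-carboxylate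
Product: 9 (6aS,10aS)-1,3-dimethoxy-6a,9-dimethyl-6a,10a-dihydro-6H-benzo[c]chromen-6-one
Conditions: Pd2(dba)3 (5 mol %), BINAP (12 mol %, whichever enantiomer leads to 9), Ag3PO4 (1.1 equiv), DMA, 90 °C
Reagents that add atoms: none
Why: Zerovalent palladium carrying BINAP inserts into the C–I bond and Ag3PO4 removes iodide, so that a cationic arylpalladium with the bisphosphine still chelated binds an alkene; this is an asymmetric intramolecular Mizoroki–Heck reaction of the known type that desymmetrises 1-substituted cyclohexa-2,5-dienes to cis-fused bicycles with a quaternary ring-fusion carbon. Syn carbopalladation of one of the two enantiotopic alkenes in the 6-exo-trig mode forms the C10a–C10b bond (C6–aryl of the target) and closes the six-membered lactone. The three-atom ester tether can reach the alkene only from its own face, so the ring fusion is cis and C6a and C10a are set together; which alkene reacts, and hence the absolute configuration, is decided by the chiral bisphosphine. Palladium then sits on C10 on the tether face, syn to H-9, which the cis-dimethyl relationship of 8 has put there; H-10a is anti and C6a bears no hydrogen, so β-hydride elimination can only give the C9=C10 alkene, conjugated with the untouched C7=C8 alkene. The selectivities needed are exo over endo closure (geometrically enforced), choice between the enantiotopic alkenes (ligand), and no re-addition of palladium hydride, for which the silver salt makes hydride loss irreversible and so protects C10a from epimerisation. The demand on the substrate is the less favoured ester rotamer with the aryl group turned toward the ring; a polar amide solvent and 90 °C are chosen to populate it while oxidative addition into the electron-rich iodide stays fast. A trans-configured ester would stall after insertion for want of a syn β-hydrogen, which is why isomeric purity of 8 is part of the design.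

Step 5
Reactants: 9 (6aS,10aS)-1,3-dimethoxy-6a,9-dimethyl-6a,10a-dihydro-6H-benzo[c]chromen-6-one
Product: 10 (6aS,10aS)-1,3-dimethoxy-6a,9-dimethyl-6a,7,8,10a-tetrahydro-6H-benzo[c]chromen-6-one
Conditions: 2-nitrobenzenesulfonyl hydrazide (added in portions), Et3N, CH2Cl2, rt
Reagents that add atoms: none
Why: Diimide released from the sulfonyl hydrazide transfers two hydrogens in a concerted syn fashion and is strongly retarded by alkene substitution, so the cis-disubstituted C7=C8 alkene (C2=C3 of the target) should be reduced ahead of the trisubstituted C9=C10 alkene (diimide reduction); no metal hydride is present that could shift the remaining alkene or epimerise C10a, and the aprotic medium leaves the aryl lactone closed.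

Step 6
Reactants: 10 (6aS,10aS)-1,3-dimethoxy-6a,9-dimethyl-6a,7,8,10a-tetrahydro-6H-benzo[c]chromen-6-one
Product: 11 (6aS,10aS)-1,3-dimethoxy-6a,9-dimethyl-6a,7,8,10a-tetrahydro-6H-benzo[c]chromen-6-ol (mixture of anomers)
Conditions: i-Bu2AlH (1.1 equiv), CH2Cl2, −78 °C; aq. KNaC4H4O6
Reagents that add atoms: none
Why: Partial reduction of a lactone with i-Bu2AlH; at −78 °C the aluminium hemiacetal, shielded by the neighbouring quaternary carbon, should persist until work-up and give the lactol, and one equivalent of hydride guards against collapse and over-reduction.

Step 7
Reactants: 11 (6aS,10aS)-1,3-dimethoxy-6a,9-dimethyl-6a,7,8,10a-tetrahydro-6H-benzo[c]chromen-6-ol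
Product: 13 2-[(1R,6R)-6-ethenyl-3,6-dimethylcyclohex-2-en-1-yl]-3,5-dimethoxyphenol, via potassium phenolate aldehyde 12 (not isolated)
Conditions: Ph3PCH3Br (4 equiv), KOtBu (4 equiv), THF, 0 °C to rt; aq. NH4Cl
Reagents that add atoms: methyltriphenylphosphonium bromide, C[P+](c1ccccc1)(c1ccccc1)c1ccccc1.[Br-]
Why: Base opens the lactol to the aldehyde phenolate 12, favoured because phenoxide is the better anion, and excess ylide methylenates the neopentyl aldehyde (Wittig reaction); the α-carbon is quaternary, so nothing can epimerise, and a neutral work-up is used because acid could add the phenol to the alkenes.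

Step 8
Reactants: 13 2-[(1R,6R)-6-ethenyl-3,6-dimethylcyclohex-2-en-1-yl]-3,5-dimethoxyphenol
Product: 14 3-[(1R,6R)-6-ethenyl-3,6-dimethylcyclohex-2-en-1-yl]-2-hydroxy-4,6-dimethoxybenzaldehyde
Conditions: MgCl2, Et3N, (CH2O)n, MeCN, reflux
Reagents that add atoms: paraformaldehyde (as formaldehyde), C=O
Why: Magnesium-mediated ortho-formylation of a phenol: the magnesium phenoxide delivers formaldehyde to the only free ortho carbon and a second formaldehyde accepts hydride, so the more exposed carbon between the two methoxy groups, which an untemplated electrophile would prefer, is left alone; the medium is not acidic enough to engage the alkenes.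

Step 9
Reactants: 14 3-[(1R,6R)-6-ethenyl-3,6-dimethylcyclohex-2-en-1-yl]-2-hydroxy-4,6-dimethoxybenzaldehyde
Product: 16 8-[(1R,6R)-6-ethenyl-3,6-dimethylcyclohex-2-en-1-yl]-5,7-dimethoxy-2H-chromen-2-one, via acyl ylide 15 (not isolated)
Conditions: Ph3P=C=C=O (1.2 equiv), toluene, 110 °C
Reagents that add atoms: (triphenylphosphoranylidene)ketene, O=C=C=P(c1ccccc1)(c1ccccc1)c1ccccc1
Why: The phenol adds across the C=C=O unit of the ketene ylide to give the stabilised acyl ylide 15, which closes on the adjacent formyl group by intramolecular Wittig reaction; the ring dictates the cis alkene of the pyranone, so neither E/Z isomerisation nor a temperature that would endanger the 1,5-diene is needed.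

Step 10
Reactants: 17 5,7-dimethoxy-2H-chromen-2-one (5,7-dimethoxycoumarin)
Product: 18 8-iodo-5,7-dimethoxy-2H-chromen-2-one
Conditions: NIS (1.05 equiv), TFA (0.3 equiv), MeCN, 0 °C to rt
Reagents that add atoms: N-iodosuccinimide, O=C1CCC(=O)N1I
Why: Electrophilic aromatic iodination; C8 is ortho to the 7-methoxy and para to the 5-methoxy group and is flanked on one side only by the ring oxygen, whereas C6 lies between two methoxy groups, the 5-methoxy being turned toward it by the peri hydrogen on C4, and C3 of the electron-poor pyranone is less nucleophilic than either.

Step 11
Reactants: 16 8-[(1R,6R)-6-ethenyl-3,6-dimethylcyclohex-2-en-1-yl]-5,7-dimethoxy-2H-chromen-2-one; 18 8-iodo-5,7-dimethoxy-2H-chromen-2-one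
Product: 19 8-[(E)-2-[(1R,2R)-2-(5,7-dimethoxy-2-oxo-2H-chromen-8-yl)-1,4-dimethylcyclohex-3-en-1-yl]ethenyl]-5,7-dimethoxy-2H-chromen-2-one
Conditions: Pd(OAc)2 (10 mol %), n-Bu4NCl, NaHCO3, DMF, 80 °C
Reagents that add atoms: none
Why: Mizoroki–Heck coupling of an aryl iodide with a monosubstituted alkene: the aryl group adds to the terminal carbon, and because C1 is quaternary the only β-hydrogens available to palladium on Ca are those on Cb, which gives the E-styrene without positional isomers; hydrogencarbonate is too weak a base to open either lactone, and the trisubstituted ring alkene and the coumarin 3,4-alkenes insert far more slowly than a terminal vinyl group.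

## Compound list

1 | 4-methylbenzoic acid (p-toluic acid) | Cc1ccc(C(=O)O)cc1 | starting material
2 | iodomethane | CI | starting material
3 | dilithium (4-methylcyclohexa-2,5-dien-1-ylidene)methanediolate | [Li+].[Li+].CC1C=CC(=C([O-])[O-])C=C1 | intermediate (not isolated)
4 | cis-1,4-dimethylcyclohexa-2,5-diene-1-carboxylic acid (both methyl groups on one face; CO2H and H-4 on the other) | C[C@@]1(C(=O)O)C=C[C@@H](C)C=C1 | intermediate
5 | 3,5-dimethoxyphenol | COc1cc(O)cc(OC)c1 | starting material
6 | 2-iodo-3,5-dimethoxyphenol | COc1cc(O)c(I)c(OC)c1 | intermediate
7 | cis-1,4-dimethylcyclohexa-2,5-diene-1-carbonyl chloride | C[C@@]1(C(=O)Cl)C=C[C@@H](C)C=C1 | intermediate (not isolated)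
8 | 2-iodo-3,5-dimethoxyphenyl cis-1,4-dimethylcyclohexa-2,5-diene-1-carboxylate (achiral; methyl groups cis) | C[C@@]1(C(=O)Oc2cc(OC)cc(OC)c2I)C=C[C@@H](C)C=C1 | intermediate
9 | (6aS,10aS)-1,3-dimethoxy-6a,9-dimethyl-6a,10a-dihydro-6H-benzo[c]chromen-6-one (cis-fused) | O=C2[C@@]1(C)C=CC(C)=C[C@H]1c3c(OC)cc(OC)cc3O2 | intermediate
10 | (6aS,10aS)-1,3-dimethoxy-6a,9-dimethyl-6a,7,8,10a-tetrahydro-6H-benzo[c]chromen-6-one | O=C2[C@@]1(C)CCC(C)=C[C@H]1c3c(OC)cc(OC)cc3O2 | intermediate
11 | (6aS,10aS)-1,3-dimethoxy-6a,9-dimethyl-6a,7,8,10a-tetrahydro-6H-benzo[c]chromen-6-ol (both anomers) | OC2[C@@]1(C)CCC(C)=C[C@H]1c3c(OC)cc(OC)cc3O2 | intermediate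
12 | potassium 2-[(1S,6S)-6-formyl-3,6-dimethylcyclohex-2-en-1-yl]-3,5-dimethoxyphenolate | O=C[C@@]1(C)CCC(C)=C[C@H]1c1c(OC)cc(OC)cc1[O-].[K+] | intermediate (not isolated)
13 | 2-[(1R,6R)-6-ethenyl-3,6-dimethylcyclohex-2-en-1-yl]-3,5-dimethoxyphenol | C=C[C@@]1(C)CCC(C)=C[C@H]1c1c(OC)cc(OC)cc1O | intermediate
14 | 3-[(1R,6R)-6-ethenyl-3,6-dimethylcyclohex-2-en-1-yl]-2-hydroxy-4,6-dimethoxybenzaldehyde | C=C[C@@]1(C)CCC(C)=C[C@H]1c1c(OC)cc(OC)c(C=O)c1O | intermediate
15 | 2-[(1R,6R)-6-ethenyl-3,6-dimethylcyclohex-2-en-1-yl]-6-formyl-3,5-dimethoxyphenyl (triphenyl-λ5-phosphanylidene)acetate | C=C[C@@]1(C)CCC(C)=C[C@H]1c1c(OC)cc(OC)c(C=O)c1OC(=O)C=P(c2ccccc2)(c2ccccc2)c2ccccc2 | intermediate (not isolated)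
16 | 8-[(1R,6R)-6-ethenyl-3,6-dimethylcyclohex-2-en-1-yl]-5,7-dimethoxy-2H-chromen-2-one | C=C[C@@]1(C)CCC(C)=C[C@H]1c1c(OC)cc(OC)c2ccc(=O)oc12 | intermediate
17 | 5,7-dimethoxy-2H-chromen-2-one (5,7-dimethoxycoumarin) | COc1cc(OC)c2ccc(=O)oc2c1 | starting material
18 | 8-iodo-5,7-dimethoxy-2H-chromen-2-one | COc1cc(OC)c2ccc(=O)oc2c1I | intermediate
19 | 8-[(E)-2-[(1R,2R)-2-(5,7-dimethoxy-2-oxo-2H-chromen-8-yl)-1,4-dimethylcyclohex-3-en-1-yl]ethenyl]-5,7-dimethoxy-2H-chromen-2-one | COc1cc(OC)c2ccc(=O)oc2c1/C=C/[C@@]1(C)CCC(C)=C[C@H]1c1c(OC)cc(OC)c2ccc(=O)oc12 | target

## Step count and least certain steps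

Total step count: 11. Longest linear sequence: 9 steps (1 to 4 to 8 to 9 to 10 to 11 to 13 to 14 to 16 to 19; steps 1, 3, 4, 5, 6, 7, 8, 9 and 11).

Step 4 (key step). Most likely to go wrong: ring closure that is slow because the ester rests almost entirely in the rotamer with the aryl group turned away from the ring. The temperature then has to rise, discrimination between the two enantiotopic alkenes erodes, and hydrodeiodination competes. Fallback, from 8 back to 9: the cyclisation is run with an achiral catalyst (Pd(OAc)2, PPh3, Ag2CO3, DMA, 110 °C), where only rate counts. This gives 9 together with its mirror image (6aR,10aR)-1,3-dimethoxy-6a,9-dimethyl-6a,10a-dihydro-6H-benzo[c]chromen-6-one F1. The two are separated by preparative chromatography on a chiral stationary phase and the route is rejoined at 9; catalyst control is thus replaced by resolution.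

Step 1. Most likely to go wrong: methylation of the enediolate from both faces at similar rates, followed by co-crystallisation of the two acids, so that no isomerically pure material is obtained at this stage. Fallback, from 1 back to 8: the unseparated mixture of 4 and trans-1,4-dimethylcyclohexa-2,5-diene-1-carboxylic acid F2 is coupled with 6 by carbodiimide activation (DCC, cat. DMAP, CH2Cl2, rt). The separation is moved to the neutral, UV-active aryl esters, where 8 is freed from 2-iodo-3,5-dimethoxyphenyl trans-1,4-dimethylcyclohexa-2,5-diene-1-carboxylate F3 by chromatography and crystallisation. The configuration is assigned by NOE between H-4 and the C1 methyl group.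

Step 5. Most likely to go wrong: incomplete discrimination within the conjugated diene, that is hydrogen transfer to the trisubstituted alkene or over-reduction when conversion is pushed, because the disubstituted alkene sits next to the quaternary carbon. Fallback, from 9 back to 10: homogeneous catalytic hydrogenation with RhCl(PPh3)3 (H2, 1 atm, benzene, rt). Selection there comes from alkene coordination to a crowded rhodium centre instead of a concerted hydrogen transfer; this fallback makes no new compound (F0).

Step 9. Most likely to go wrong: sluggish O–H addition of the hindered, hydrogen-bonded phenol to the ketene ylide, so that 14 lingers and degrades. Fallback, from 14 back to 16: the C3=C4 bond is made first by Z-selective Still–Gennari olefination (methyl bis(2,2,2-trifluoroethyl)phosphonoacetate, KN(SiMe3)2 (2 equiv), 18-crown-6, THF, −78 °C), which needs no acylation of the phenol. It gives methyl (2Z)-3-{3-[(1R,6R)-6-ethenyl-3,6-dimethylcyclohex-2-en-1-yl]-2-hydroxy-4,6-dimethoxyphenyl}prop-2-enoate F4. Its phenol closes onto the cis ester with loss of methanol on warming or on brief treatment with mild acid, giving 16.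

Step 10. Most likely to go wrong: loss of site selectivity, with iodination at C6 or C3 competing with C8. Fallback, from 6 back to 18: the iodine is taken from a compound in which its position is already fixed. Magnesium-mediated ortho-formylation of 6 (MgCl2, Et3N, (CH2O)n, MeCN, reflux) gives 2-hydroxy-3-iodo-4,6-dimethoxybenzaldehyde F5. Ph3P=C=C=O in toluene at 110 °C then closes the pyranone through 2-formyl-6-iodo-3,5-dimethoxyphenyl (triphenyl-λ5-phosphanylidene)acetate F6 (not isolated) to give 18.

Step 11. Most likely to go wrong: slow migratory insertion between a di-ortho-substituted arylpalladium and an alkene on a quaternary carbon beside a bulky aryl group, so that hydrodeiodination of 18 and catalyst decay take over. Fallback, from 16 back to 19: the bond is made by transmetalation and reductive elimination, which needs no insertion. Cross-metathesis of 16 with 4,4,5,5-tetramethyl-2-vinyl-1,3,2-dioxaborolane in excess (second-generation Grubbs catalyst, CH2Cl2, 40 °C) should give 8-[(1R,6R)-3,6-dimethyl-6-[(E)-2-(4,4,5,5-tetramethyl-1,3,2-dioxaborolan-2-yl)ethenyl]cyclohex-2-en-1-yl]-5,7-dimethoxy-2H-chromen-2-one F7; an alkene on a quaternary carbon does not homodimerise. Suzuki–Miyaura coupling of F7 with 18 (Pd(dppf)Cl2, K3PO4, THF/H2O, 60 °C) then gives 19 with retention of the E geometry.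

## Further compounds

F1 | step 4 | (6aR,10aR)-1,3-dimethoxy-6a,9-dimethyl-6a,10a-dihydro-6H-benzo[c]chromen-6-one | O=C2[C@]1(C)C=CC(C)=C[C@@H]1c3c(OC)cc(OC)cc3O2
F2 | step 1 | trans-1,4-dimethylcyclohexa-2,5-diene-1-carboxylic acid | C[C@]1(C(=O)O)C=C[C@@H](C)C=C1
F3 | step 1 | 2-iodo-3,5-dimethoxyphenyl trans-1,4-dimethylcyclohexa-2,5-diene-1-carboxylate | C[C@]1(C(=O)Oc2cc(OC)cc(OC)c2I)C=C[C@@H](C)C=C1
F0 | step 5 | none | none
F4 | step 9 | methyl (2Z)-3-{3-[(1R,6R)-6-ethenyl-3,6-dimethylcyclohex-2-en-1-yl]-2-hydroxy-4,6-dimethoxyphenyl}prop-2-enoate | C=C[C@@]1(C)CCC(C)=C[C@H]1c1c(OC)cc(OC)c(/C=C\C(=O)OC)c1O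
F5 | step 10 | 2-hydroxy-3-iodo-4,6-dimethoxybenzaldehyde | O=Cc1c(OC)cc(OC)c(I)c1O
F6 | step 10 | 2-formyl-6-iodo-3,5-dimethoxyphenyl (triphenyl-λ5-phosphanylidene)acetate | O=Cc1c(OC)cc(OC)c(I)c1OC(=O)C=P(c1ccccc1)(c1ccccc1)c1ccccc1
F7 | step 11 | 8-[(1R,6R)-3,6-dimethyl-6-[(E)-2-(4,4,5,5-tetramethyl-1,3,2-dioxaborolan-2-yl)ethenyl]cyclohex-2-en-1-yl]-5,7-dimethoxy-2H-chromen-2-one | CC1(C)OB(/C=C/[C@@]2(C)CCC(C)=C[C@H]2c2c(OC)cc(OC)c3ccc(=O)oc23)OC1(C)C
A1 | alternative 1 | 5,7-dimethoxy-8-[(1R,6S)-3,6-dimethyl-6-{[tri(propan-2-yl)silyl]ethynyl}cyclohex-2-en-1-yl]-2H-chromen-2-one | CC(C)[Si](C#C[C@@]1(C)CCC(C)=C[C@H]1c1c(OC)cc(OC)c2ccc(=O)oc12)(C(C)C)C(C)C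
A2 | alternative 1 | N'-[(1E,2R,5Z)-6-iodo-2,5-dimethyl-2-{[tri(propan-2-yl)silyl]ethynyl}hex-5-en-1-ylidene]-4-methylbenzenesulfonohydrazide | CC(C)[Si](C#C[C@@](/C=N/NS(=O)(=O)c1ccc(C)cc1)(C)CC/C(C)=C\I)(C(C)C)C(C)C
A3 | alternative 1 | (5,7-dimethoxy-2-oxo-2H-chromen-8-yl)boronic acid | COc1cc(OC)c2ccc(=O)oc2c1B(O)O
A4 | alternative 2 | 8-[(1R,6R)-6-ethenyl-3,6-dimethylcyclohex-2-en-1-yl]-5,7-dimethoxy-2H-chromen-2-one | C=C[C@@]1(C)CCC(C)=C[C@H]1c1c(OC)cc(OC)c2ccc(=O)oc12
A5 | alternative 2 | 5,7-dimethoxy-8-[(1R,4R)-4-methyl-4-(3-methylbut-3-en-1-yl)cyclobut-2-en-1-yl]-2H-chromen-2-one | C1=C[C@@H](c2c(OC)cc(OC)c3ccc(=O)oc23)[C@]1(C)CCC(C)=C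
A6 | alternative 3 | methyl 1,3-dimethoxy-9-methyl-6-oxo-10-(trimethylsilyl)-6a,7,10,10a-tetrahydro-6H-benzo[c]chromene-6a-carboxylate (cis-fused, configuration as in the SMILES) | O=C2[C@@]1(C(=O)OC)CC=C(C)[C@H]([Si](C)(C)C)[C@H]1c3c(OC)cc(OC)cc3O2
A7 | alternative 3 | methyl 5,7-dimethoxy-2-oxo-2H-chromene-3-carboxylate | COC(=O)c1cc2c(OC)cc(OC)cc2oc1=O
A8 | alternative 3 | trimethyl[(1E)-2-methylbuta-1,3-dien-1-yl]silane | C=C/C(C)=C/[Si](C)(C)C
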